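# Proposed synthesis of CNP0144204.1 (26) by a Johnson–Claisen route

## Analysis of the target

The target 26 is a (2S)-flavanone. Ring A is a phloroglucinol nucleus with free hydroxyls at C5 and C7 and a ten-carbon chain on C6. Ring C is the dihydropyranone that holds the C2 stereocentre, and ring B is a 3',4'-dihydroxy-5'-methoxyphenyl group. The chain is C1''H2–C2''H=C3''(CH3)–C4''H2–C5''H2–C6''H(OH)–C7''(CH3)=C8''H2, with an E-trisubstituted alkene and an (R)-configured secondary allylic alcohol. C2 and C6'' are eleven bonds apart and cannot influence each other, so each has to be set by a reagent. C2 epimerizes in base by reversible opening of ring C to the 2'-hydroxychalcone, and the ring B catechol oxidizes in basic, aerated media. The C5 and C7 hydroxyls flank the chain and can add to C3'' under strong acid, and the allylic carbinol can ionize. The hard points are therefore the placement of the chain on C6 and not on C8, the E geometry at C2''=C3'', the acylation of an electron-rich ring that carries acid-labile groups, and an endgame restricted to mild acid. The strategy rests on the unit C1''–C2''=C3''(CH3)–C4''–C5'', which is what an orthoester Claisen rearrangement of a 2-methylallylic alcohol at C2'' produces. The terminus C6''(OH)–C7''(CH3)=C8''H2 is the same 2-methylallylic alcohol motif once more.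

## Retrosynthetic reasoning

**26 to 25 (protecting groups only).** The five hydroxyls of 26 are masked in 25 as four aryl MOM ethers and one TBS ether. No skeletal bond is cut. These groups survive organolithium, Grignard, hydride and aqueous-base steps, and all fall in one mild acidic methanolysis, which is the only kind of final step the chain and C2 tolerate.

**25 to 24 (O1–C2).** Ring C is opened at the O1–C2 bond to the 2'-hydroxychalcone 24. This is the retro-oxa-Michael that threatens C2 in base, used here in the forward sense under a chiral catalyst, so that C2 is set last and never meets a strong base. The single free phenol of 24 sits para to the chain, and this alone decides that the chain ends on C6 and not on C8.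

**24 to 21 and 23 (C-alpha=C-beta).** The enone is cut at its double bond into the methyl ketone 21 and the aldehyde 23, a Claisen–Schmidt pair. 23 is the bis-MOM ether of the commercial aldehyde 22, so ring B costs one step.

**21 to 20 to 18 (aryl–acetyl bond, via 19).** The free phenol of 21 is the TIPS ether in 20, and the acetyl group of 20 is traced to the bromine of 18. A Friedel–Crafts or Fries acylation would need Lewis acids that strip MOM ethers and attack the chain. Directed lithiation would deprotonate the doubly activated C1'' methylene. A bromine placed early, before any alkene exists, is the latent acetyl group. Bromine–lithium exchange (19) followed by a Weinreb-type acetyl donor then gives the ketone at the one position that leads to the 6-substituted flavanone.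

**18 to 17 to 16 (C6''–H) and 16 to 15 plus 9 (C6''–C7'').** The TBS ether 18 comes from the carbinol 17, and 17 from the isopropenyl ketone 16 by enantioselective reduction. The α-methylvinyl and unbranched alkyl groups differ enough for catalyst control. 16 is cut at C6''–C7'' into the Weinreb amide 15 and the isopropenyl Grignard reagent 9, which recreates the 2-methylallyl motif at the far end of the chain.

**15 to 14 to 10 plus 11 (C4''–C5'' and the C2''=C3'' alkene).** The amide 15 is the ester 14 in another oxidation-level guise. 14 is disconnected by the retro-Johnson–Claisen into the racemic allylic alcohol 10 and the orthoester 11. This cut removes the alkene geometry problem, because the chair transition state sets it, and it destroys a stereocentre, so 10 needs no asymmetric synthesis.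

**10 to 8 plus 9, and 8 to 7 to 6.** The carbinol 10 is cut at C2''–C3'' into the arylacetaldehyde 8 and the same Grignard reagent 9. 8 is the oxidation product of the alcohol 7, and 7 is the ring bromide of 6.

**6 to 3 plus 4 (via 5), and 3 to 2 to 1.** The aryl–C1'' bond is cut to the aryllithium 5 and ethylene oxide 4, which supplies C1'' and C2''. 5 comes from the triether 3 by lithiation between the two MOM ethers. The TIPS ether para to that position marks the oxygen that becomes O1. 3 is made from phloroglucinol 1 through the mono-silyl ether 2.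

## Alternatives that were turned down

**Alternative 1: ring A built last by a Claisen condensation.** The cut is C4a–C5. The precursor is the methyl ester A1, a β-keto ester that carries the finished (2S)-2-aryl-2,3-dihydropyran-4-one and the silylated chain on its α-carbon. In the forward step Mg(OMe)2 would form the extended enolate of the dihydropyranone, whose α-carbon (C4a) attacks the ester carbonyl (C5), and the new ring enolizes to the 5,7-diol A2.
- For: the chain is on C6 by construction, the ring A hydroxyls appear free, and no electron-rich arene has to be acylated. On these three points this plan is stronger than the chosen one.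
- Against: the base that forms the extended enolate can also deprotonate C3 and expel O1 by E1cB, which scrambles C2 before ring A closes.
- Against: a triketo ester of this kind can close through oxygen to a pyrone instead of through carbon.
- Against: A1 still needs the complete (2E,6R) chain as an allylic electrophile, so the alkene and the carbinol remain unsolved, and ring C needs its own asymmetric construction.
- Comparison: the chosen route gives up the protecting-group economy and in return uses a cheap aromatic ring A, exposes C2 only to a weakly basic amine catalyst and mild acid, and solves the chain within the strategy.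

**Alternative 2: asymmetric conjugate arylation of a chromone.** The cut is C2–C1'. The boronic acid A4 would add to C2 of the chromone A3 under [RhCl(C2H4)2]2 (monovalent rhodium) and a chiral diene, giving A5, which is identical with 25.
- For: C2 is set by a catalyst class with a stronger record of enantiocontrol than chalcone cyclization, and ring B enters late and convergently. On C2 this plan is the stronger one.
- Against: A3 is a vinylogous ester deactivated by two oxygen donors and crowded by the C5 ether next to the carbonyl, so it is a poor acceptor.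
- Against: A4 is an electron-rich boronic acid prone to protodeboronation in the aqueous basic medium.
- Against: the rhodium enolate of the product can eliminate O1 and erode the new centre.
- Against: A3 would have to be made from 21 in two further steps, and A4 from an aryl halide instead of the aldehyde 22.
- Comparison: this plan leaves the whole chain problem untouched, so it is an endgame variant and not a rival for the chain. The chosen route reaches 25 from 21 in two steps with the more electrophilic open-chain enone.

**Alternative 3: methylalumination and benzylic coupling.** The cuts are C3''–CH3 and C1''–C2''. The alkyne A6 would add methyl and aluminium syn under AlMe3 and Cp2ZrCl2, and the alkenylalane would be coupled in the same pot with the benzylic chloride A7 under Pd(PPh3)4 (zerovalent palladium) to give A8.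
- For: the route is convergent, and syn-carbometalation fixes the E geometry at least as firmly as a Claisen chair, probably more so. The carbinol is made early on a small fragment.
- Against: A7 is a benzylic chloride with three oxygen donors on the ring. It ionizes very easily and would be hard to prepare and keep.
- Against: the MOM ethers of A7 and the silyl ether oxygen of A6 would sit in an excess of strongly Lewis acidic AlMe3.
- Against: A6 needs an enantioselective synthesis of its own, so the total count does not fall, and A8 has no handle for the ring A acyl group.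
- Comparison: the chosen route is more linear, but it avoids the labile benzyl halide, builds every chain C–C bond from one Grignard reagent used twice and one orthoester, and carries the acyl handle from the start.

Key step: step 7

## Assumptions

- The facial sense of the thiourea of step 16 is not asserted. A first run shows which of the pseudoenantiomeric quinidine- and quinine-derived catalysts favours the 2S flavanone.
- Isopropenylmagnesium bromide 9 is used as the commercial THF solution, and the aldehyde 22 is bought.
- The side-chain numbering C1''–C8'' of the target is used for all intermediates.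

## Route

Step 1
Reactants: 1 phloroglucinol
Product: 2 5-(triisopropylsilyloxy)benzene-1,3-diol
Conditions: TIPSCl (1.0 equiv), imidazole, DMF, 0 °C to rt; 1 in threefold excess
Reagents that add atoms: triisopropylsilyl chloride, CC(C)[Si](Cl)(C(C)C)C(C)C
Why: Silylation of a phenol with a silyl chloride and imidazole; the excess of the cheap, water-soluble triol 1 should bias the statistics towards the mono-ether, and unreacted 1 is washed out with water.

Step 2
Reactants: 2 mono-TIPS ether of phloroglucinol
Product: 3 1,3-bis(methoxymethoxy)-5-(triisopropylsilyloxy)benzene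
Conditions: MOMCl, i-Pr2NEt, CH2Cl2, 0 °C to rt
Reagents that add atoms: chloromethyl methyl ether, COCCl
Why: O-alkylation of both remaining phenols by the chloromethyl ether under amine base (Williamson-type acetal formation); the hindered aryl silyl ether is inert to these conditions.

Step 3
Reactants: 3 triether; 4 ethylene oxide
Product: 6 2-[2,6-bis(methoxymethoxy)-4-(triisopropylsilyloxy)phenyl]ethan-1-ol, via aryllithium 5 (not isolated)
Conditions: n-BuLi, THF, 0 °C; then ethylene oxide, 0 °C to rt; aq. NH4Cl
Reagents that add atoms: compound 4, ethylene oxide, C1CO1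
Why: Directed ortho-metalation: the position between the two MOM ethers is doubly coordinated and the bulky TIPS ether shields its own ortho positions, so 5 should form regioselectively. The aryllithium then opens the epoxide by SN2 attack, and no lithium halide is present to divert the epoxide to a halohydrin.

Step 4
Reactants: 6 arylethanol
Product: 7 2-[3-bromo-2,6-bis(methoxymethoxy)-4-(triisopropylsilyloxy)phenyl]ethan-1-ol
Conditions: NBS (1.0 equiv), MeCN, −20 to 0 °C, dark
Reagents that add atoms: N-bromosuccinimide, O=C1CCC(=O)N1Br
Why: Electrophilic aromatic bromination; the two free ring positions are equivalent and each is ortho or para to three oxygen donors, so one equivalent at low temperature should brominate once, and no alkene is yet present to compete. The bromine is the latent acetyl group of ring A.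

Step 5
Reactants: 7 bromo alcohol
Product: 8 [3-bromo-2,6-bis(methoxymethoxy)-4-(triisopropylsilyloxy)phenyl]acetaldehyde
Conditions: Dess–Martin periodinane, NaHCO3, CH2Cl2, 0 °C to rt
Reagents that add atoms: none
Why: Dess–Martin oxidation of the primary alcohol stops at the aldehyde under buffered, non-acidic conditions; the enolizable arylacetaldehyde is used at once without chromatography.

Step 6
Reactants: 8 arylacetaldehyde; 9 isopropenylmagnesium bromide
Product: 10 racemic 1-[3-bromo-2,6-bis(methoxymethoxy)-4-(triisopropylsilyloxy)phenyl]-3-methylbut-3-en-2-ol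
Conditions: 9, anhydrous CeCl3, THF, −78 °C; aq. NH4Cl
Reagents that add atoms: compound 9, isopropenylmagnesium bromide, C=C(C)[Mg]Br
Why: 1,2-Addition of an alkenyl organometallic to an aldehyde; transmetalation to the less basic organocerium suppresses enolization of the arylacetaldehyde, and the aryl bromide does not exchange with the Grignard reagent at −78 °C. The carbinol centre is made racemic on purpose, since step 7 erases it.

Step 7
Reactants: 10 racemic allylic alcohol; 11 triethyl orthoacetate
Product: 14 ethyl (4E)-6-[3-bromo-2,6-bis(methoxymethoxy)-4-(triisopropylsilyloxy)phenyl]-4-methylhex-4-enoate, via mixed orthoester 12 (not isolated), via ketene acetal 13 (not isolated)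
Conditions: 11 (neat, excess), EtCO2H (cat.), 135–140 °C, EtOH distilled off
Reagents that add atoms: compound 11, triethyl orthoacetate, CCOC(C)(OCC)OCC
Why: Johnson–Claisen (orthoester Claisen) rearrangement: propionic acid catalyses exchange of one ethoxy group of 11 for the alcohol to give the mixed orthoester 12, which loses ethanol to the allyl ketene acetal 13. 13 undergoes a concerted [3,3]-sigmatropic shift in which the ketene CH2 (future C5'') bonds to the isopropenyl CH2 (future C4'') while the C2''–O bond breaks, giving the C2''=C3'' alkene and the ester carbon C6''. The closest known reaction type is the orthoester Claisen rearrangement of secondary 2-methylalk-1-en-3-ols to (E)-4-methylalk-4-enoates. No ring is closed and no stereocentre is formed; the carbinol centre of 10 is consumed, which is why 10 may be racemic. The selectivity needed is E geometry: in the chair transition state the CH2Ar group on C2'' takes the equatorial position to avoid a 1,3-diaxial contact with the ethoxy group on the ketene acetal carbon, and this places C1'' trans to C4''. Distilling off ethanol drives both equilibria forward. The weak acid should leave the aryl MOM ethers, the TIPS ether and the aryl bromide untouched.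

Step 8
Reactants: 14 ethyl ester
Product: 15 (4E)-6-[3-bromo-2,6-bis(methoxymethoxy)-4-(triisopropylsilyloxy)phenyl]-N-methoxy-N,4-dimethylhex-4-enamide
Conditions: MeNH(OMe)·HCl, i-PrMgCl, THF, −20 to 0 °C
Reagents that add atoms: N,O-dimethylhydroxylamine hydrochloride, CNOC.Cl
Why: Aminolysis of the ester by the chloromagnesium amide of N,O-dimethylhydroxylamine gives the Weinreb amide; at this temperature the hindered, electron-rich aryl bromide should not undergo bromine–magnesium exchange.

Step 9
Reactants: 15 Weinreb amide; 9 isopropenylmagnesium bromide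
Product: 16 (6E)-8-[3-bromo-2,6-bis(methoxymethoxy)-4-(triisopropylsilyloxy)phenyl]-2,6-dimethylocta-1,6-dien-3-one
Conditions: 9, THF, −20 to 0 °C; poured into cold aq. NH4Cl
Reagents that add atoms: compound 9, isopropenylmagnesium bromide, C=C(C)[Mg]Br
Why: Weinreb ketone synthesis: the chelated tetrahedral adduct holds until work-up, so one isopropenyl group is delivered and C7'', its methyl and C8'' are in place. The cold, weakly acidic quench limits conjugate addition of the released hydroxylamine to the enone.

Step 10
Reactants: 16 isopropenyl ketone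
Product: 17 (3R,6E)-8-[3-bromo-2,6-bis(methoxymethoxy)-4-(triisopropylsilyloxy)phenyl]-2,6-dimethylocta-1,6-dien-3-ol
Conditions: (S)-1-butyl-3,3-diphenyltetrahydro-1H,3H-pyrrolo[1,2-c][1,3,2]oxazaborole (0.2 equiv), catecholborane, toluene, −78 °C; MeOH, then aq. NaHCO3
Reagents that add atoms: none
Why: Corey–Bakshi–Shibata reduction: the α-methylvinyl group acts as the large substituent and the unbranched CH2CH2 chain as the small one, so the (S)-oxazaborolidine should deliver hydride to the face that gives the (R)-carbinol, by analogy with acetophenone giving (R)-1-phenylethanol. Catecholborane at −78 °C is chosen because it does not hydroborate the two alkenes.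

Step 11
Reactants: 17 (R)-allylic alcohol
Product: 18 tert-butyl({(3R,6E)-8-[3-bromo-2,6-bis(methoxymethoxy)-4-(triisopropylsilyloxy)phenyl]-2,6-dimethylocta-1,6-dien-3-yl}oxy)dimethylsilane
Conditions: TBSCl, imidazole, DMF, rt
Reagents that add atoms: tert-butyldimethylsilyl chloride, CC(C)(C)[Si](C)(C)Cl
Why: Silylation of the secondary allylic alcohol; the TBS ether removes the acidic OH before the organolithium step and falls together with the MOM groups at the end.

Step 12
Reactants: 18 aryl bromide
Product: 20 1-{3-[(2E,6R)-6-(tert-butyldimethylsilyloxy)-3,7-dimethylocta-2,7-dien-1-yl]-2,4-bis(methoxymethoxy)-6-(triisopropylsilyloxy)phenyl}ethan-1-one, via aryllithium 19 (not isolated)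
Conditions: t-BuLi (2.0 equiv), THF, −78 °C; then MeC(O)N(OMe)Me, −78 to −40 °C; aq. NH4Cl
Reagents that add atoms: N-methoxy-N-methylacetamide, CC(=O)N(C)OC
Why: Bromine–lithium exchange at −78 °C should outrun deprotonation of the benzylic-allylic C1'' methylene and O-to-C migration of the bulky TIPS group. Acylation of 19 by the Weinreb amide stops at the ketone.

Step 13
Reactants: 20 TIPS-protected acetophenone
Product: 21 1-{3-[(2E,6R)-6-(tert-butyldimethylsilyloxy)-3,7-dimethylocta-2,7-dien-1-yl]-6-hydroxy-2,4-bis(methoxymethoxy)phenyl}ethan-1-one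
Conditions: Bu4NF, AcOH, THF, 0 °C
Reagents that add atoms: none
Why: Fluoride-mediated desilylation; the aryl silyl ether, whose leaving group is a phenoxide stabilized by the ortho acetyl group, should cleave far faster than the secondary alkyl TBS ether. Acetic acid buffers the phenoxide.

Step 14
Reactants: 22 3,4-dihydroxy-5-methoxybenzaldehyde
Product: 23 3-methoxy-4,5-bis(methoxymethoxy)benzaldehyde
Conditions: MOMCl, i-Pr2NEt, CH2Cl2, 0 °C to rt
Reagents that add atoms: chloromethyl methyl ether, COCCl
Why: O-alkylation of both catechol hydroxyls (Williamson-type acetal formation), which masks the oxidation-prone catechol for the basic condensation.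

Step 15
Reactants: 21 2'-hydroxyacetophenone; 23 ring B aldehyde
Product: 24 (2E)-1-{3-[(2E,6R)-6-(tert-butyldimethylsilyloxy)-3,7-dimethylocta-2,7-dien-1-yl]-6-hydroxy-2,4-bis(methoxymethoxy)phenyl}-3-[3-methoxy-4,5-bis(methoxymethoxy)phenyl]prop-2-en-1-one
Conditions: KOH, EtOH/H2O, 0 °C to rt; aq. NH4Cl at 0 °C
Reagents that add atoms: compound 23, 3-methoxy-4,5-bis(methoxymethoxy)benzaldehyde, COCOc1cc(C=O)cc(OC)c1OCOC
Why: Claisen–Schmidt condensation: the ketone enolate adds to the non-enolizable aldehyde and the aldol eliminates by E1cB to the conjugated (E)-enone. MOM and TBS ethers are stable to hydroxide, and a cold, near-neutral work-up keeps the chalcone from closing to racemic flavanone.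

Step 16
Reactants: 24 2'-hydroxychalcone
Product: 25 (2S)-6-[(2E,6R)-6-(tert-butyldimethylsilyloxy)-3,7-dimethylocta-2,7-dien-1-yl]-2-[3-methoxy-4,5-bis(methoxymethoxy)phenyl]-5,7-bis(methoxymethoxy)-2,3-dihydro-4H-chromen-4-one
Conditions: N-[3,5-bis(trifluoromethyl)phenyl]thiourea of 9-amino-9-deoxy-epi-quinidine or 9-amino-9-deoxy-epi-quinine (10 mol%; pseudoenantiomer chosen for (2S)-25), toluene, rt
Reagents that add atoms: none
Why: Enantioselective intramolecular oxa-Michael addition (6-endo-trig) of a 2'-hydroxychalcone under bifunctional cinchona-thiourea catalysis: the quinuclidine deprotonates the hydrogen-bonded phenol while the thiourea binds the enone carbonyl. The chiral ion pair should add the phenoxide to one face of C-beta and so set C2; the remote C6'' centre has no influence. The position of the only free phenol, para to the chain, fixes the chain on C6.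

Step 17
Reactants: 25 protected flavanone
Product: 26 (2S)-2-(3,4-dihydroxy-5-methoxyphenyl)-5,7-dihydroxy-6-[(2E,6R)-6-hydroxy-3,7-dimethylocta-2,7-dien-1-yl]-2,3-dihydro-4H-chromen-4-one
Conditions: 3 M aq. HCl, MeOH, rt to 40 °C
Reagents that add atoms: none
Why: Acid-catalysed methanolysis of the four aryl methoxymethyl acetals and of the silyl ether. Dilute HCl near room temperature should be too mild to protonate the C2''=C3'' alkene, ionize the allylic carbinol or open ring C, so both stereocentres should be kept.

## Compound list

1 | phloroglucinol | Oc1cc(O)cc(O)c1 | starting material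
2 | 5-(triisopropylsilyloxy)benzene-1,3-diol | Oc1cc(O)cc(O[Si](C(C)C)(C(C)C)C(C)C)c1 | intermediate
3 | 1,3-bis(methoxymethoxy)-5-(triisopropylsilyloxy)benzene | COCOc1cc(OCOC)cc(O[Si](C(C)C)(C(C)C)C(C)C)c1 | intermediate
4 | ethylene oxide | C1CO1 | starting material
5 | [2,6-bis(methoxymethoxy)-4-(triisopropylsilyloxy)phenyl]lithium | [Li]c1c(OCOC)cc(O[Si](C(C)C)(C(C)C)C(C)C)cc1OCOC | intermediate
6 | 2-[2,6-bis(methoxymethoxy)-4-(triisopropylsilyloxy)phenyl]ethan-1-ol | OCCc1c(OCOC)cc(O[Si](C(C)C)(C(C)C)C(C)C)cc1OCOC | intermediate
7 | 2-[3-bromo-2,6-bis(methoxymethoxy)-4-(triisopropylsilyloxy)phenyl]ethan-1-ol | OCCc1c(OCOC)cc(O[Si](C(C)C)(C(C)C)C(C)C)c(Br)c1OCOC | intermediate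
8 | [3-bromo-2,6-bis(methoxymethoxy)-4-(triisopropylsilyloxy)phenyl]acetaldehyde | O=CCc1c(OCOC)cc(O[Si](C(C)C)(C(C)C)C(C)C)c(Br)c1OCOC | intermediate
9 | isopropenylmagnesium bromide | C=C(C)[Mg]Br | starting material
10 | racemic 1-[3-bromo-2,6-bis(methoxymethoxy)-4-(triisopropylsilyloxy)phenyl]-3-methylbut-3-en-2-ol | C=C(C)C(O)Cc1c(OCOC)cc(O[Si](C(C)C)(C(C)C)C(C)C)c(Br)c1OCOC | intermediate
11 | triethyl orthoacetate | CCOC(C)(OCC)OCC | starting material
12 | mixed orthoester, the 1,1-diethoxyethyl ether of 10 | C=C(C)C(Cc1c(OCOC)cc(O[Si](C(C)C)(C(C)C)C(C)C)c(Br)c1OCOC)OC(C)(OCC)OCC | intermediate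
13 | allyl ketene acetal, the 1-ethoxyvinyl ether of 10 | C=C(C)C(Cc1c(OCOC)cc(O[Si](C(C)C)(C(C)C)C(C)C)c(Br)c1OCOC)OC(=C)OCC | intermediate
14 | ethyl (4E)-6-[3-bromo-2,6-bis(methoxymethoxy)-4-(triisopropylsilyloxy)phenyl]-4-methylhex-4-enoate | CCOC(=O)CC/C(C)=C/Cc1c(OCOC)cc(O[Si](C(C)C)(C(C)C)C(C)C)c(Br)c1OCOC | intermediate
15 | (4E)-6-[3-bromo-2,6-bis(methoxymethoxy)-4-(triisopropylsilyloxy)phenyl]-N-methoxy-N,4-dimethylhex-4-enamide | CON(C)C(=O)CC/C(C)=C/Cc1c(OCOC)cc(O[Si](C(C)C)(C(C)C)C(C)C)c(Br)c1OCOC | intermediate
16 | (6E)-8-[3-bromo-2,6-bis(methoxymethoxy)-4-(triisopropylsilyloxy)phenyl]-2,6-dimethylocta-1,6-dien-3-one | C=C(C)C(=O)CC/C(C)=C/Cc1c(OCOC)cc(O[Si](C(C)C)(C(C)C)C(C)C)c(Br)c1OCOC | intermediate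
17 | (3R,6E)-8-[3-bromo-2,6-bis(methoxymethoxy)-4-(triisopropylsilyloxy)phenyl]-2,6-dimethylocta-1,6-dien-3-ol | C=C(C)[C@H](O)CC/C(C)=C/Cc1c(OCOC)cc(O[Si](C(C)C)(C(C)C)C(C)C)c(Br)c1OCOC | intermediate
18 | tert-butyl({(3R,6E)-8-[3-bromo-2,6-bis(methoxymethoxy)-4-(triisopropylsilyloxy)phenyl]-2,6-dimethylocta-1,6-dien-3-yl}oxy)dimethylsilane | C=C(C)[C@H](O[Si](C)(C)C(C)(C)C)CC/C(C)=C/Cc1c(OCOC)cc(O[Si](C(C)C)(C(C)C)C(C)C)c(Br)c1OCOC | intermediate
19 | aryllithium formed from 18 by bromine–lithium exchange | C=C(C)[C@H](O[Si](C)(C)C(C)(C)C)CC/C(C)=C/Cc1c(OCOC)cc(O[Si](C(C)C)(C(C)C)C(C)C)c([Li])c1OCOC | intermediate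
20 | 1-{3-[(2E,6R)-6-(tert-butyldimethylsilyloxy)-3,7-dimethylocta-2,7-dien-1-yl]-2,4-bis(methoxymethoxy)-6-(triisopropylsilyloxy)phenyl}ethan-1-one | C=C(C)[C@H](O[Si](C)(C)C(C)(C)C)CC/C(C)=C/Cc1c(OCOC)cc(O[Si](C(C)C)(C(C)C)C(C)C)c(C(C)=O)c1OCOC | intermediate
21 | 1-{3-[(2E,6R)-6-(tert-butyldimethylsilyloxy)-3,7-dimethylocta-2,7-dien-1-yl]-6-hydroxy-2,4-bis(methoxymethoxy)phenyl}ethan-1-one | C=C(C)[C@H](O[Si](C)(C)C(C)(C)C)CC/C(C)=C/Cc1c(OCOC)cc(O)c(C(C)=O)c1OCOC | intermediate
22 | 3,4-dihydroxy-5-methoxybenzaldehyde | COc1cc(C=O)cc(O)c1O | starting material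
23 | 3-methoxy-4,5-bis(methoxymethoxy)benzaldehyde | COCOc1cc(C=O)cc(OC)c1OCOC | intermediate
24 | (2E)-1-{3-[(2E,6R)-6-(tert-butyldimethylsilyloxy)-3,7-dimethylocta-2,7-dien-1-yl]-6-hydroxy-2,4-bis(methoxymethoxy)phenyl}-3-[3-methoxy-4,5-bis(methoxymethoxy)phenyl]prop-2-en-1-one | C=C(C)[C@H](O[Si](C)(C)C(C)(C)C)CC/C(C)=C/Cc1c(OCOC)cc(O)c(C(=O)/C=C/c2cc(OC)c(OCOC)c(OCOC)c2)c1OCOC | intermediate
25 | (2S)-6-[(2E,6R)-6-(tert-butyldimethylsilyloxy)-3,7-dimethylocta-2,7-dien-1-yl]-2-[3-methoxy-4,5-bis(methoxymethoxy)phenyl]-5,7-bis(methoxymethoxy)-2,3-dihydro-4H-chromen-4-one | C=C(C)[C@H](O[Si](C)(C)C(C)(C)C)CC/C(C)=C/Cc1c(OCOC)cc2c(c1OCOC)C(=O)C[C@@H](c1cc(OCOC)c(OCOC)c(OC)c1)O2 | intermediate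
26 | (2S)-2-(3,4-dihydroxy-5-methoxyphenyl)-5,7-dihydroxy-6-[(2E,6R)-6-hydroxy-3,7-dimethylocta-2,7-dien-1-yl]-2,3-dihydro-4H-chromen-4-one | C=C(C)[C@H](O)CC/C(C)=C/Cc1c(O)cc2c(c1O)C(=O)C[C@@H](c1cc(O)c(O)c(OC)c1)O2 | target

## Step count and least certain steps

Total: 17 steps. Longest linear sequence: 16 steps (steps 1 to 13 and 15 to 17). Step 14 is a one-step branch for ring B.

**Step 7 (key step).** The most likely failure is acid-promoted loss of the allylic, homobenzylic oxygen function at 140 °C, that is, ionization and elimination towards an aryl-conjugated diene. Slow acetal exchange at the MOM ethers over the long heating time is the second concern. Erosion of E selectivity is the least likely. The fallback sets out from 10 and returns to the route at 15, and replaces hot acid by a base-mediated rearrangement at low temperature. Acetylation of 10 (Ac2O, pyridine, DMAP) gives racemic 1-[3-bromo-2,6-bis(methoxymethoxy)-4-(triisopropylsilyloxy)phenyl]-3-methylbut-3-en-2-yl acetate F1. LiN(i-Pr)2 and Me3SiCl in THF at −78 °C convert it into the trimethylsilyl ketene acetal F2. F2 rearranges on warming to room temperature (Ireland–Claisen) through the same chair and gives, after aqueous work-up, (4E)-6-[3-bromo-2,6-bis(methoxymethoxy)-4-(triisopropylsilyloxy)phenyl]-4-methylhex-4-enoic acid F3. Coupling of F3 with MeNH(OMe)·HCl (EDC·HCl, i-Pr2NEt, CH2Cl2) gives 15.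

**Step 16.** Facial selectivity may be insufficient. The ring closure is also reversible, so the product can re-open and re-close without control, and an uncatalysed background cyclization can dilute the selectivity. The fallback sets out from 24 and returns at 25, and replaces catalyst control by separation and recycling. NaOAc in refluxing EtOH closes ring C without induction and gives 25 together with its (2R)-epimer F4. The two are diastereomers because C6'' is fixed, and they are separated by preparative HPLC on a chiral stationary phase. F4 is re-opened to 24 with KOH in EtOH and cyclized again.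

**Step 12.** The silyl group may migrate from oxygen to the neighbouring lithiated carbon. Alternatively the hindered aryllithium may take a proton from the acetamide instead of adding to it, which returns debrominated material. The fallback sets out from 18 and returns at 21, and removes the silyl group before the carbanion is made. Bu4NF with AcOH in THF at 0 °C gives 2-bromo-4-[(2E,6R)-6-(tert-butyldimethylsilyloxy)-3,7-dimethylocta-2,7-dien-1-yl]-3,5-bis(methoxymethoxy)phenol F5. MeLi (1 equiv) followed by t-BuLi (2 equiv) at −78 °C gives the O,C-dilithio species F6. N-methoxy-N-methylacetamide acylates F6 at carbon to give 21 directly, so 20 is bypassed.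

**Step 10.** The catalyst may discriminate incompletely between the α-methylvinyl group and the unbranched chain, and conjugate reduction may compete. The fallback sets out from 16 and returns at 17, and replaces asymmetric reduction by kinetic resolution. Luche reduction (NaBH4, CeCl3·7H2O, MeOH, −40 °C) gives the racemic alcohol F7. Sharpless kinetic resolution (Ti(OiPr)4, L-(+)-diisopropyl tartrate, t-BuOOH (0.6 equiv), 4 Å sieves, CH2Cl2, −20 °C) should epoxidize the (S)-enantiomer to the epoxy alcohol F8 and leave the (R)-alcohol 17, which is isolated by chromatography.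

**Step 17.** A freed C5 or C7 hydroxyl may add to C3'' under acid and close a chroman ring. The allylic carbinol may ionize, or ring C may open and epimerize C2 if the acid is too strong or the reaction too warm. The fallback sets out from 25 and ends at 26, and removes the two kinds of protecting group separately without a protic acid. ZnBr2 and n-PrSH in CH2Cl2 at 0 °C cleave the four MOM ethers and give the TBS ether of the target F9. HF·pyridine in THF/pyridine at 0 °C then removes the silyl group.

## Further compounds

F1 | step 7 | racemic 1-[3-bromo-2,6-bis(methoxymethoxy)-4-(triisopropylsilyloxy)phenyl]-3-methylbut-3-en-2-yl acetate | C=C(C)C(OC(C)=O)Cc1c(OCOC)cc(O[Si](C(C)C)(C(C)C)C(C)C)c(Br)c1OCOC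
F2 | step 7 | trimethylsilyl ketene acetal of F1 | C=C(C)C(Cc1c(OCOC)cc(O[Si](C(C)C)(C(C)C)C(C)C)c(Br)c1OCOC)OC(=C)O[Si](C)(C)C
F3 | step 7 | (4E)-6-[3-bromo-2,6-bis(methoxymethoxy)-4-(triisopropylsilyloxy)phenyl]-4-methylhex-4-enoic acid | OC(=O)CC/C(C)=C/Cc1c(OCOC)cc(O[Si](C(C)C)(C(C)C)C(C)C)c(Br)c1OCOC
F4 | step 16 | (2R)-epimer of 25 | C=C(C)[C@H](O[Si](C)(C)C(C)(C)C)CC/C(C)=C/Cc1c(OCOC)cc2c(c1OCOC)C(=O)C[C@H](c1cc(OCOC)c(OCOC)c(OC)c1)O2
F5 | step 12 | 2-bromo-4-[(2E,6R)-6-(tert-butyldimethylsilyloxy)-3,7-dimethylocta-2,7-dien-1-yl]-3,5-bis(methoxymethoxy)phenol | C=C(C)[C@H](O[Si](C)(C)C(C)(C)C)CC/C(C)=C/Cc1c(OCOC)cc(O)c(Br)c1OCOC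
F6 | step 12 | O,C-dilithio species of F5 | C=C(C)[C@H](O[Si](C)(C)C(C)(C)C)CC/C(C)=C/Cc1c(OCOC)cc(O[Li])c([Li])c1OCOC
F7 | step 10 | racemic (6E)-8-[3-bromo-2,6-bis(methoxymethoxy)-4-(triisopropylsilyloxy)phenyl]-2,6-dimethylocta-1,6-dien-3-ol | C=C(C)C(O)CC/C(C)=C/Cc1c(OCOC)cc(O[Si](C(C)C)(C(C)C)C(C)C)c(Br)c1OCOC
F8 | step 10 | (1S,4E)-6-[3-bromo-2,6-bis(methoxymethoxy)-4-(triisopropylsilyloxy)phenyl]-4-methyl-1-[(2R)-2-methyloxiran-2-yl]hex-4-en-1-ol | C[C@@]1(CO1)[C@@H](O)CC/C(C)=C/Cc2c(OCOC)cc(O[Si](C(C)C)(C(C)C)C(C)C)c(Br)c2OCOC
F9 | step 17 | (2S)-6-[(2E,6R)-6-(tert-butyldimethylsilyloxy)-3,7-dimethylocta-2,7-dien-1-yl]-2-(3,4-dihydroxy-5-methoxyphenyl)-5,7-dihydroxy-2,3-dihydro-4H-chromen-4-one | C=C(C)[C@H](O[Si](C)(C)C(C)(C)C)CC/C(C)=C/Cc1c(O)cc2c(c1O)C(=O)C[C@@H](c1cc(O)c(O)c(OC)c1)O2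
A1 | alternative 1 | methyl 2-[(2E,6R)-6-(tert-butyldimethylsilyloxy)-3,7-dimethylocta-2,7-dien-1-yl]-4-{(2S)-2-[3-methoxy-4,5-bis(methoxymethoxy)phenyl]-4-oxo-3,4-dihydro-2H-pyran-6-yl}-3-oxobutanoate | COC(=O)C(C/C=C(C)/CC[C@@H](O[Si](C)(C)C(C)(C)C)C(C)=C)C(=O)CC1=CC(=O)C[C@@H](c2cc(OCOC)c(OCOC)c(OC)c2)O1
A2 | alternative 1 | (2S)-6-[(2E,6R)-6-(tert-butyldimethylsilyloxy)-3,7-dimethylocta-2,7-dien-1-yl]-5,7-dihydroxy-2-[3-methoxy-4,5-bis(methoxymethoxy)phenyl]-2,3-dihydro-4H-chromen-4-one | C=C(C)[C@H](O[Si](C)(C)C(C)(C)C)CC/C(C)=C/Cc1c(O)cc2c(c1O)C(=O)C[C@@H](c1cc(OCOC)c(OCOC)c(OC)c1)O2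
A3 | alternative 2 | 6-[(2E,6R)-6-(tert-butyldimethylsilyloxy)-3,7-dimethylocta-2,7-dien-1-yl]-5,7-bis(methoxymethoxy)-4H-chromen-4-one | C=C(C)[C@H](O[Si](C)(C)C(C)(C)C)CC/C(C)=C/Cc1c(OCOC)cc2occc(=O)c2c1OCOC
A4 | alternative 2 | [3-methoxy-4,5-bis(methoxymethoxy)phenyl]boronic acid | COc1cc(B(O)O)cc(OCOC)c1OCOC
A5 | alternative 2 | (2S)-6-[(2E,6R)-6-(tert-butyldimethylsilyloxy)-3,7-dimethylocta-2,7-dien-1-yl]-2-[3-methoxy-4,5-bis(methoxymethoxy)phenyl]-5,7-bis(methoxymethoxy)-2,3-dihydro-4H-chromen-4-one | C=C(C)[C@H](O[Si](C)(C)C(C)(C)C)CC/C(C)=C/Cc1c(OCOC)cc2c(c1OCOC)C(=O)C[C@@H](c1cc(OCOC)c(OCOC)c(OC)c1)O2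
A6 | alternative 3 | (3R)-3-(tert-butyldimethylsilyloxy)-2-methylhept-1-en-6-yne | C=C(C)[C@H](O[Si](C)(C)C(C)(C)C)CCC#C
A7 | alternative 3 | 2-(chloromethyl)-1,3-bis(methoxymethoxy)-5-(triisopropylsilyloxy)benzene | ClCc1c(OCOC)cc(O[Si](C(C)C)(C(C)C)C(C)C)cc1OCOC
A8 | alternative 3 | tert-butyl({(3R,6E)-8-[2,6-bis(methoxymethoxy)-4-(triisopropylsilyloxy)phenyl]-2,6-dimethylocta-1,6-dien-3-yl}oxy)dimethylsilane | C=C(C)[C@H](O[Si](C)(C)C(C)(C)C)CC/C(C)=C/Cc1c(OCOC)cc(O[Si](C(C)C)(C(C)C)C(C)C)cc1OCOC
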